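Ring A is opened at C1–C2 and C3–C4, so that C2–C3 becomes a cis-vinylene unit inserted between ring B's two arms. In one pot, palladium joins cis-1,2-dichloroethene first to C1 (Negishi coupling of the alkylzinc) and then to C4 (6-exo reductive Heck cyclization onto an isopropenyl group). The step exploits that C1 is a neopentyl CH2 on quaternary C10 and that C4 becomes the quaternary gem-dimethyl carbon of ring A: neither alkylpalladium has a β-hydrogen. The precursor is a ring B cyclohexanone with CH2I on C10, isopropenyl on C5 and the side chain on C9, made from (−)-verbenone, whose cyclobutane carries C4 and both methyls; singlet oxygen then sets the axial C3 oxygen.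

Key step: step 8

Remark on the structure: atoms are numbered as in labdanes (ring A = C1–C5, C10; ring B = C5–C10; side chain C11–C16; C17 exocyclic methylene; C18/C19 on C4; C20 on C10). The target is (3S,5S,9R,10S,13R), i.e. the ent-labdane series with the 3-acetoxy group axial (anti to C20).
Assumption: commercial (1S)-(−)-verbenone is used enantiopure (upgraded if necessary), and PhMe2SiCH2MgCl is prepared beforehand from commercial (chloromethyl)dimethylphenylsilane and magnesium.

Step 1
Reactants: 1 (R)-3-methylglutaric acid monomethyl ester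
Product: 2 methyl (3R)-5-hydroxy-3-methylpentanoate
Conditions: BH3·SMe2, THF, 0 °C to rt; H2O
Reagents that add atoms: none
Why: Chemoselective borane reduction of the free carboxylic acid beside the methyl ester; the purchased C13 stereocenter is not touched and the crude hydroxy ester is used at once to avoid lactonization.

Step 2
Reactants: 2 methyl (3R)-5-hydroxy-3-methylpentanoate
Product: 3 methyl (3S)-5-iodo-3-methylpentanoate
Conditions: I2, PPh3, imidazole, CH2Cl2, 0 °C
Reagents that add atoms: iodine, [I][I]
Why: Appel iodination of the primary alcohol (SN2 at CH2); the stereocenter is unchanged in space and only its descriptor switches from R to S because iodine alters the priorities.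

Step 3
Reactants: 4 (1S,5S)-(−)-verbenone
Product: 5 silyl enol ether of the C10 conjugate adduct
Conditions: PhMe2SiCH2MgCl, CuBr·SMe2 (10 mol %), Me3SiCl, THF, −78 to −20 °C; Et3N, pentane, filtration
Reagents that add atoms: (dimethylphenylsilyl)methylmagnesium chloride, C[Si](C)(C[Mg]Cl)c1ccccc1; chlorotrimethylsilane, C[Si](C)(C)Cl
Why: Copper-catalysed, silyl-chloride-accelerated conjugate addition to the β,β-disubstituted enone should deliver the CH2Si arm (future C1) to the face opposite the gem-dimethyl cyclobutane bridge, which sets quaternary C10 with C20 cis and C1 trans to the future C4, and the enolate is trapped as the silyl enol ether.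

Step 4
Reactants: 5 silyl enol ether of the C10 conjugate adduct; 3 methyl (3S)-5-iodo-3-methylpentanoate
Product: 7 C9-alkylated bicyclic silyl ketone, via lithium enolate 6 (not isolated)
Conditions: MeLi, THF, 0 °C; then 3, DMPU, −40 °C to rt
Reagents that add atoms: none
Why: Methyllithium cleaves the silyl enol ether to the regiodefined lithium enolate (the other α-carbon is a bridgehead and cannot enolize), which undergoes enolate C-alkylation with the primary iodide, expected from the face opposite the gem-dimethyl bridge; the C9 configuration does not matter here because it is equilibrated in step 6.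

Step 5
Reactants: 7 C9-alkylated bicyclic silyl ketone
Product: 8 bicyclic hydroxymethyl ketone
Conditions: KBr, AcOOH, NaOAc, AcOH, rt
Reagents that add atoms: peracetic acid, CC(=O)OO
Why: Fleming–Tamao oxidation: bromodesilylation of the phenyl group and peracid-induced shift of the primary alkyl group from silicon to oxygen should give the C1 alcohol, with no stereocenter involved.

Step 6
Reactants: 8 bicyclic hydroxymethyl ketone
Product: 10 ring B hydroxymethyl isopropenyl ketone, via enol acetate diacetate 9 (not isolated)
Conditions: Ac2O, Zn(OAc)2, CH2Cl2, rt; BF3·OEt2, 0 °C; then K2CO3, MeOH, rt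
Reagents that add atoms: none
Why: After acetylation of the alcohol, Lewis-acid activation of the ketone should trigger the strain-releasing, retro-aldol-type cleavage of the cyclobutane bond between the α-bridgehead carbon and the CMe2 carbon (a fragmentation established for nopinone-type ketones), the tertiary C4 cation losing a methyl proton to give the isopropenyl group and enol acetate 9; methanolysis then frees alcohol and ketone and equilibrates the α-stereocenter C9 to the epimer with the side chain equatorial and cis to C20.

Step 7
Reactants: 10 ring B hydroxymethyl isopropenyl ketone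
Product: 11 ring B iodomethyl isopropenyl ketone
Conditions: I2, PPh3, imidazole, toluene, 60 °C
Reagents that add atoms: iodine, [I][I]
Why: Appel iodination of the neopentyl-type primary alcohol under near-neutral conditions, chosen because base would close a cyclopropane between C9 and C1 in this γ-iodo ketone; no stereocenter is affected.

Step 8
Reactants: 11 ring B iodomethyl isopropenyl ketone; 12 cis-1,2-dichloroethene
Product: 15 Δ2-decalone methyl ester, via alkylzinc iodide 13 (not isolated), via Z-chloroalkene 14 (not isolated)
Conditions: Zn, LiCl, THF, 50 °C; 12 (5 equiv), Pd(PPh3)4 (5 mol %), 40 °C; volatiles off; HCO2Na, Pd(OAc)2 (10 mol %), P(t-Bu)3·HBF4, DMF, 90 °C (one pot)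
Reagents that add atoms: none
Why: Zinc inserts into the C1–I bond and zerovalent palladium couples alkylzinc 13 with one C–Cl bond of 12 (oxidative addition, transmetalation, reductive elimination with retention of the cis geometry) to give 14; on heating with the more electron-rich catalyst the remaining alkenyl chloride adds oxidatively, the alkenylpalladium inserts the isopropenyl C=C, and formate (by decarboxylation to a palladium hydride) reduces the resulting primary alkylpalladium to the second methyl group on C4. The closest known reaction types are the stereoretentive Negishi mono-coupling of cis-1,2-dichloroethene and the formate-terminated (reductive) intramolecular Heck reaction, run here as a domino in one flask. Ring A closes by 6-exo-trig carbopalladation, C3 bonding to the internal alkene carbon C4. No new stereocenter is formed (C4 bears two methyl groups and C2=C3 is necessarily cis in the ring), and the trans ring fusion is dictated by the trans arrangement of the C1 arm on C10 and the isopropenyl group on C5 fixed in step 3. The step needs mono-coupling of 12, exo rather than endo insertion, and hydride capture before the CH2–Pd intermediate can cyclize back onto C2=C3; these are secured by the excess of 12, by the usual exo preference of Heck cyclizations, and by the absence of a β-hydrogen on both alkylpalladium species (C10 and C4 are quaternary) with formate in excess.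

Step 9
Reactants: 15 Δ2-decalone methyl ester
Product: 17 axial 3-hydroxy decalone methyl ester, via allylic hydroperoxide 16 (not isolated)
Conditions: O2, tetraphenylporphyrin (cat.), visible light, CH2Cl2, 0 °C; then H2 (1 atm), Pd/C, EtOAc, rt
Reagents that add atoms: oxygen, O=O
Why: Schenck ene reaction of singlet oxygen: only C1 carries allylic hydrogens (C4 is quaternary), so oxygen must bond to C3 with shift of the alkene to C1=C2, on the face of the pseudo-axial C1–H and anti to the axial C20 and C4 methyl groups, which sets the axial C3–O configuration; hydrogenation then reduces both the O–O bond and C1=C2.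

Step 10
Reactants: 17 axial 3-hydroxy decalone methyl ester
Product: 18 methyl 3-hydroxylabd-8(17)-en-15-oate
Conditions: Ph3PCH3Br, KOtBu, toluene, 80 °C
Reagents that add atoms: methyltriphenylphosphonium bromide, C[P+](c1ccccc1)(c1ccccc1)c1ccccc1.[Br-]
Why: Wittig methylenation of the C8 ketone with excess ylide (the free alcohol is tolerated as its alkoxide), standard for 8-oxo-labdanes; any residual C9 epimer should converge to the equatorial side chain under the basic conditions before C9 is locked.

Step 11
Reactants: 18 methyl 3-hydroxylabd-8(17)-en-15-oate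
Product: 20 3-hydroxylabd-8(17)-en-15-oic acid, via lithium carboxylate 19 (not isolated)
Conditions: LiOH, THF/MeOH/H2O, rt; then 1 M HCl
Reagents that add atoms: lithium hydroxide, [Li+].[OH-]
Why: Saponification of the unhindered methyl ester, done before acetylation so that no ester selectivity is needed.

Step 12
Reactants: 20 3-hydroxylabd-8(17)-en-15-oic acid
Product: 22 (3S,5S,9R,10S,13R)-3-acetoxylabd-8(17)-en-15-oic acid, via mixed anhydride 21 (not isolated)
Conditions: Ac2O, pyridine, DMAP (cat.), CH2Cl2, rt; then H2O/THF
Reagents that add atoms: acetic anhydride, CC(=O)OC(C)=O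
Why: DMAP-catalysed acetylation of the axial secondary alcohol with retention at C3; the transient mixed anhydride at C15 is hydrolysed during the aqueous work-up.

Compound list
1 | (R)-3-methylglutaric acid monomethyl ester [(3R)-5-methoxy-3-methyl-5-oxopentanoic acid] | OC(=O)C[C@@H](C)CC(=O)OC | starting material
2 | methyl (3R)-5-hydroxy-3-methylpentanoate | OCC[C@@H](C)CC(=O)OC | intermediate
3 | methyl (3S)-5-iodo-3-methylpentanoate (C11–C16 unit) | ICC[C@@H](C)CC(=O)OC | intermediate
4 | (1S,5S)-(−)-verbenone [(1S,5S)-4,6,6-trimethylbicyclo[3.1.1]hept-3-en-2-one] | CC1=CC(=O)[C@H]2C[C@@H]1C2(C)C | starting material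
5 | 4-[(dimethylphenylsilyl)methyl]-4,6,6-trimethyl-2-(trimethylsilyloxy)bicyclo[3.1.1]hept-2-ene; CH2Si arm on C4 anti to the CMe2 bridge (C4 = labdane C10) | C[Si](C)(C)OC1=C[C@](C)(C[Si](C)(C)c2ccccc2)[C@@H]3C[C@H]1C3(C)C | intermediate
6 | lithium enolate corresponding to 5 | [Li+].[O-]C1=C[C@](C)(C[Si](C)(C)c2ccccc2)[C@@H]3C[C@H]1C3(C)C | intermediate
7 | methyl (3R)-5-{4-[(dimethylphenylsilyl)methyl]-4,6,6-trimethyl-2-oxobicyclo[3.1.1]hept-3-yl}-3-methylpentanoate; side chain anti to the CMe2 bridge (major C9 epimer shown; C9 is re-set in step 6) | O=C1[C@H](CC[C@@H](C)CC(=O)OC)[C@](C)(C[Si](C)(C)c2ccccc2)[C@@H]3C[C@H]1C3(C)C | intermediate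
8 | methyl (3R)-5-[4-(hydroxymethyl)-4,6,6-trimethyl-2-oxobicyclo[3.1.1]hept-3-yl]-3-methylpentanoate (configuration as in 7) | O=C1[C@H](CC[C@@H](C)CC(=O)OC)[C@](C)(CO)[C@@H]3C[C@H]1C3(C)C | intermediate
9 | methyl (3R)-5-[2-acetoxy-6-(acetoxymethyl)-6-methyl-5-(prop-1-en-2-yl)cyclohex-2-en-1-yl]-3-methylpentanoate (ring-opened enol acetate; isopropenyl trans to CH2OAc) | CC(=O)OC1=CC[C@H](C(C)=C)[C@@](C)(COC(C)=O)[C@H]1CC[C@@H](C)CC(=O)OC | intermediate
10 | methyl (3R)-5-[2-(hydroxymethyl)-2-methyl-6-oxo-3-(prop-1-en-2-yl)cyclohexyl]-3-methylpentanoate; isopropenyl trans to CH2OH and cis to CH3, side chain cis to CH3 (labdane C5, C9, C10 as in the target) | O=C1CC[C@H](C(C)=C)[C@@](C)(CO)[C@@H]1CC[C@@H](C)CC(=O)OC | intermediate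
11 | methyl (3R)-5-[2-(iodomethyl)-2-methyl-6-oxo-3-(prop-1-en-2-yl)cyclohexyl]-3-methylpentanoate (configuration as in 10) | O=C1CC[C@H](C(C)=C)[C@@](C)(CI)[C@@H]1CC[C@@H](C)CC(=O)OC | intermediate
12 | cis-1,2-dichloroethene | Cl/C=C\Cl | starting material
13 | alkylzinc iodide formed from 11 (C1–ZnI) | O=C1CC[C@H](C(C)=C)[C@@](C)(C[Zn]I)[C@@H]1CC[C@@H](C)CC(=O)OC | intermediate
14 | (Z)-3-chloroprop-2-enyl compound (C1–C2H=C3H–Cl on C10) | O=C1CC[C@H](C(C)=C)[C@@](C)(C/C=C\Cl)[C@@H]1CC[C@@H](C)CC(=O)OC | intermediate
15 | methyl 8-oxo-17-norlabd-2-en-15-oate of the ent-series (trans-decalin; C5, C9, C10, C13 as in the target) | O=C1CC[C@@H]2C(C)(C)C=CC[C@@]2(C)[C@@H]1CC[C@@H](C)CC(=O)OC | intermediate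
16 | methyl 3-hydroperoxy-8-oxo-17-norlabd-1-en-15-oate (OOH axial, anti to C20) | O=C1CC[C@@H]2C(C)(C)[C@@H](OO)C=C[C@@]2(C)[C@@H]1CC[C@@H](C)CC(=O)OC | intermediate
17 | methyl 3-hydroxy-8-oxo-17-norlabdan-15-oate (axial 3-OH, anti to C20) | O=C1CC[C@@H]2C(C)(C)[C@@H](O)CC[C@@]2(C)[C@@H]1CC[C@@H](C)CC(=O)OC | intermediate
18 | methyl 3-hydroxylabd-8(17)-en-15-oate (axial 3-OH; ent-series) | C=C1CC[C@@H]2C(C)(C)[C@@H](O)CC[C@@]2(C)[C@@H]1CC[C@@H](C)CC(=O)OC | intermediate
19 | lithium 3-hydroxylabd-8(17)-en-15-oate | C=C1CC[C@@H]2C(C)(C)[C@@H](O)CC[C@@]2(C)[C@@H]1CC[C@@H](C)CC(=O)[O-].[Li+] | intermediate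
20 | 3-hydroxylabd-8(17)-en-15-oic acid (axial 3-OH; ent-series) | C=C1CC[C@@H]2C(C)(C)[C@@H](O)CC[C@@]2(C)[C@@H]1CC[C@@H](C)CC(=O)O | intermediate
21 | acetic 3-acetoxylabd-8(17)-en-15-oic anhydride | C=C1CC[C@@H]2C(C)(C)[C@@H](OC(C)=O)CC[C@@]2(C)[C@@H]1CC[C@@H](C)CC(=O)OC(C)=O | intermediate
22 | (3S,5S,9R,10S,13R)-3-acetoxylabd-8(17)-en-15-oic acid (CNP0281344.1) | C=C1CC[C@@H]2C(C)(C)[C@@H](OC(C)=O)CC[C@@]2(C)[C@@H]1CC[C@@H](C)CC(=O)O | target

Total step count: 12. Longest linear sequence: 11 steps (steps 1, 2 and 4–12, from 1); from verbenone 4 it is 10 steps (steps 3–12).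

Steps most likely to fail

Step 8 (key step). The alkenylpalladium chloride may be reduced by formate before it cyclizes, or transmetalation of the hindered neopentyl zinc reagent may be too slow, so that ring A does not close. The fallback sets out from 10 and returns at 17, building C1–C2 by olefination and C3–C4 by radical addition to a carbonyl instead of by palladium. Dess–Martin oxidation of 10 gives the neopentyl aldehyde F1. Wittig reaction with Ph3P=CHCHO gives the (E)-enal F2, and conjugate reduction with [(Ph3P)CuH]6 gives the saturated aldehyde F3. Fe(acac)3/PhSiH3 then transfers a hydrogen atom to the isopropenyl group, and the tertiary C4 radical adds 6-exo to the aldehyde carbon; reduction of the alkoxy radical should give 17, which is separated from its equatorial C3 epimer.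

Step 4. C-Alkylation of the hindered enolate next to quaternary C10 may be slow, with proton transfer to the ester-bearing iodide or O-alkylation taking over.

Step 9. The ene reaction of singlet oxygen with a cis-disubstituted cyclohexene is slow, so incomplete conversion and bleaching of the sensitizer are likely. The fallback sets out from 15 and returns at 17, replacing the ene reaction by epoxide chemistry. Dimethyldioxirane should epoxidize C2=C3 from the face anti to C20 and the axial C4 methyl group, giving the 2,3-epoxide F4. Trans-diaxial opening at C2 with PhSeNa gives the axial 3-hydroxy 2-phenylselenide F5, and Bu3SnH/AIBN removes selenium to give 17.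

Further compounds
F1 | step 8 | methyl (3R)-5-[2-formyl-2-methyl-6-oxo-3-(prop-1-en-2-yl)cyclohexyl]-3-methylpentanoate (configuration as in 10) | O=C1CC[C@H](C(C)=C)[C@@](C)(C=O)[C@@H]1CC[C@@H](C)CC(=O)OC
F2 | step 8 | (E)-enal from F1 (C1=C2–C3HO on C10) | O=C1CC[C@H](C(C)=C)[C@@](C)(/C=C/C=O)[C@@H]1CC[C@@H](C)CC(=O)OC
F3 | step 8 | saturated aldehyde (C1H2–C2H2–C3HO on C10) | O=C1CC[C@H](C(C)=C)[C@@](C)(CCC=O)[C@@H]1CC[C@@H](C)CC(=O)OC
F4 | step 9 | methyl 2,3-epoxy-8-oxo-17-norlabdan-15-oate (epoxide anti to C20) | O=C1CC[C@@H]2C(C)(C)[C@H]3O[C@H]3C[C@@]2(C)[C@@H]1CC[C@@H](C)CC(=O)OC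
F5 | step 9 | methyl 3-hydroxy-8-oxo-2-(phenylselanyl)-17-norlabdan-15-oate (3-OH and 2-SePh trans-diaxial) | O=C1CC[C@@H]2C(C)(C)[C@@H](O)[C@H]([Se]c3ccccc3)C[C@@]2(C)[C@@H]1CC[C@@H](C)CC(=O)OC
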